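**Retrosynthetic overview**
- The target is unveiled by hydrogenolysis of its (S)-benzyl acetal; the only stereocentre is set one step earlier by an enantioselective C–O acetalization of the racemic lactol.
- The central seven-membered dioxepinone ring is cut at the ester C–O bond (lactonization) and the diaryl ether C–O bond (SNAr), giving a ring A fluoro acid and a ring B catechol-type phthalide.
- Ring B (phthalide lactol) comes from 2,4,5-trimethoxybenzoic acid by ortho-lithiation and formylation; ring A comes from 3-fluoro-5-methylanisole by one-pot formylation and carboxylation.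
- Ring order: phthalide lactone ring (step 1), then dioxepinone ring (steps 4 and 5), then the stereocentre (step 6), then unveiling (step 7).

Assumption: the lactol carbon is the only stereocentre and is (S) as drawn; because free hydroxyphthalide lactols can racemise by ring–chain tautomerism, it is fixed as a benzyl acetal in the last-but-one step and released under neutral, cold conditions, and the acid catalyst is used as the enantiomer that delivers (S).

**Step 1**
Reactants: 1 2,4,5-trimethoxybenzoic acid
Product: 3 rac-3-hydroxy-4,5,7-trimethoxy-2-benzofuran-1(3H)-one, via dilithiated benzoate 2 (not isolated)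
Conditions: s-BuLi (2.2 equiv), TMEDA, THF, −78 °C; DMF, −78 °C to rt; 2 M HCl
Reagents that add atoms: N,N-dimethylformamide CN(C)C=O
Why: Carboxylate-directed ortho-metalation takes place at C-6, the only position flanked by the carboxylate and a methoxy group, and DMF formylation followed by acid closes the 2-formylbenzoic acid to its lactol, whose new stereocentre is formed racemic.

**Step 2**
Reactants: 3 rac-3-hydroxy-4,5,7-trimethoxy-2-benzofuran-1(3H)-one
Product: 5 rac-4,5,7-trihydroxy-3-methoxy-2-benzofuran-1(3H)-one, via tetrahydroxyphthalide 4 (not isolated)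
Conditions: BBr3 (5 equiv), CH2Cl2, −78 °C to rt; then MeOH, reflux
Reagents that add atoms: methanol CO
Why: BBr3 ether cleavage removes all three aryl methyl groups, and the HBr/MeOH formed on quenching converts the lactol into its cyclic methyl pseudo-ester (acid-catalysed acetalization), which locks the ring-closed phthalide form needed in step 4.

**Step 3**
Reactants: 6 1-fluoro-3-methoxy-5-methylbenzene
Product: 10 2-fluoro-3-formyl-4-methoxy-6-methylbenzoic acid, via aryllithium 7 (not isolated), via lithium hemiaminal alkoxide 8 (not isolated), via ring-lithiated hemiaminal alkoxide 9 (not isolated)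
Conditions: n-BuLi (1.05 equiv), THF, −78 °C; DMF (1.0 equiv), −78 °C; s-BuLi (1.3 equiv), PMDTA, −78 °C; CO2; 2 M HCl
Reagents that add atoms: N,N-dimethylformamide CN(C)C=O; carbon dioxide O=C=O
Why: Directed ortho-metalation first occurs between F and OMe, the DMF adduct serves as an in situ protected aldehyde (alpha-amino alkoxide), and the second, acidity-controlled lithiation next to fluorine (s-BuLi/PMDTA) is trapped by carboxylation.

**Step 4**
Reactants: 5 rac-4,5,7-trihydroxy-3-methoxy-2-benzofuran-1(3H)-one; 10 2-fluoro-3-formyl-4-methoxy-6-methylbenzoic acid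
Product: 11 rac-2-[(5,7-dihydroxy-3-methoxy-1-oxo-1,3-dihydro-2-benzofuran-4-yl)oxy]-3-formyl-4-methoxy-6-methylbenzoic acid
Conditions: t-BuOK (4.0 equiv), degassed DMSO, Ar, rt to 70 °C; 1 M HCl
Reagents that add atoms: none
Why: Nucleophilic aromatic substitution (SNAr) of the fluoride activated by the ortho formyl group; in the trianion of 5 the 4-oxide is the only phenoxide not conjugated to the lactone carbonyl and therefore the most nucleophilic, by analogy with the selective meta-O-alkylation of catechol carbonyl dianions.

**Step 5**
Reactants: 11 rac-2-[(5,7-dihydroxy-3-methoxy-1-oxo-1,3-dihydro-2-benzofuran-4-yl)oxy]-3-formyl-4-methoxy-6-methylbenzoic acid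
Product: 13 racemic lactol depsidone (racemic target), via methyl acetal depsidone 12 (not isolated)
Conditions: TFAA (4 equiv), toluene (0.01 M), rt; then TFA–H2O (4:1), 45 °C
Reagents that add atoms: water O
Why: Mixed-anhydride lactonization, in which only the 5-OH next to the ether oxygen can reach the activated ring A carboxyl to close the seven-membered depsidone ester, followed by acid hydrolysis of the methyl pseudo-ester to the free lactol.

**Step 6**
Reactants: 13 racemic lactol depsidone
Product: 14 (S)-benzyl acetal depsidone
Conditions: BnOH (2 equiv), 3,3′-bis(2,4,6-triisopropylphenyl)-1,1′-binaphthyl-2,2′-diyl hydrogen phosphate (5 mol %, whichever enantiomer leads to the (S)-acetal), 5 Å MS, CH2Cl2, −20 °C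
Reagents that add atoms: benzyl alcohol OCc1ccccc1
Why: Proposed new method: a chiral phosphoric acid catalysed enantioselective dehydrative acetalization of a 3-hydroxyphthalide, in which the lactol racemises through its open 2-formylbenzoic acid form, benzyl alcohol gives a hemiacetal, the bifunctional acid ionises it to an O-benzyl oxocarbenium ion paired with the chiral phosphate, and the neighbouring carboxylic acid (hydrogen-bonded to the P=O) closes the lactone C–O bond on one face to give the (S)-acetal, which as an acylal-type acetal no longer ionises at −20 °C; the closest known reaction types are chiral phosphoric acid catalysed asymmetric transacetalization of hydroxy acetals, N,O-acetal formation from 3-hydroxyisoindolinones, and the racemic acid-catalysed pseudo-ester formation of 2-formylbenzoic acids.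

**Step 7**
Reactants: 14 (S)-benzyl acetal depsidone
Product: 15 target depsidone with (S)-lactol
Conditions: H2 (1 atm), 10% Pd/C, EtOAc, 0 °C; cold filtration and evaporation
Reagents that add atoms: none
Why: Hydrogenolysis of the benzyl ether breaks only the O–CH2Ph bond, so the acetal carbon keeps its (S) configuration, and the neutral aprotic medium avoids the acid- or base-promoted ring–chain tautomerism that would racemise the lactol.

**Compound list**
1 | 2,4,5-trimethoxybenzoic acid | COc1cc(OC)c(OC)cc1C(=O)O | starting material
2 | lithium 6-lithio-2,4,5-trimethoxybenzoate (not isolated) | [Li]c1c(OC)c(OC)cc(OC)c1C(=O)O[Li] | intermediate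
3 | rac-3-hydroxy-4,5,7-trimethoxy-2-benzofuran-1(3H)-one (lactol of 6-formyl-2,4,5-trimethoxybenzoic acid) | COc1cc(OC)c(OC)c2c1C(=O)OC2O | intermediate
4 | rac-3,4,5,7-tetrahydroxy-2-benzofuran-1(3H)-one (not isolated) | Oc1cc(O)c(O)c2c1C(=O)OC2O | intermediate
5 | rac-4,5,7-trihydroxy-3-methoxy-2-benzofuran-1(3H)-one | Oc1cc(O)c(O)c2c1C(=O)OC2OC | intermediate
6 | 1-fluoro-3-methoxy-5-methylbenzene (3-fluoro-5-methylanisole) | COc1cc(C)cc(F)c1 | starting material
7 | (2-fluoro-6-methoxy-4-methylphenyl)lithium (not isolated) | [Li]c1c(F)cc(C)cc1OC | intermediate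
8 | lithium (dimethylamino)(2-fluoro-6-methoxy-4-methylphenyl)methanolate (not isolated) | CN(C)C(O[Li])c1c(F)cc(C)cc1OC | intermediate
9 | lithium (dimethylamino)(2-fluoro-3-lithio-6-methoxy-4-methylphenyl)methanolate (not isolated) | CN(C)C(O[Li])c1c(F)c([Li])c(C)cc1OC | intermediate
10 | 2-fluoro-3-formyl-4-methoxy-6-methylbenzoic acid | COc1cc(C)c(C(=O)O)c(F)c1C=O | intermediate
11 | rac-2-[(5,7-dihydroxy-3-methoxy-1-oxo-1,3-dihydro-2-benzofuran-4-yl)oxy]-3-formyl-4-methoxy-6-methylbenzoic acid | COc1cc(C)c(C(=O)O)c(Oc2c(O)cc(O)c3c2C(OC)OC3=O)c1C=O | intermediate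
12 | racemic methyl acetal depsidone: the target skeleton with OCH3 in place of the lactol OH (not isolated) | COc1cc(C)c2c(c1C=O)Oc1c(cc(O)c3c1C(OC)OC3=O)OC2=O | intermediate
13 | racemic lactol depsidone: the target as a 1:1 mixture of both lactol configurations | COc1cc(C)c2c(c1C=O)Oc1c(cc(O)c3c1C(O)OC3=O)OC2=O | intermediate
14 | (S)-benzyl acetal depsidone: the target with OCH2Ph in place of the lactol OH, S at the acetal carbon | COc1cc(C)c2c(c1C=O)Oc1c(cc(O)c3c1[C@@H](OCc1ccccc1)OC3=O)OC2=O | intermediate
15 | target depsidone: ring A is a 3-formyl-4-methoxy-6-methylbenzoyl unit and ring B a (3S)-3,7-dihydroxyphthalide; ring A C-2 is joined by an ether oxygen to phthalide C-4 and the ring A carboxyl forms the ester with the oxygen on phthalide C-5 | COc1cc(C)c2c(c1C=O)Oc1c(cc(O)c3c1[C@@H](O)OC3=O)OC2=O | target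

**Step count**
Total step count: 7. Longest linear sequence: 6 steps (steps 1, 2, 4, 5, 6, 7).

**Three steps most likely to fail**

Step 6 (the proposed new enantioselective acetalization). Risks are low enantioselectivity, an uncatalysed background reaction, or slow turnover with this poorly soluble polyphenol. The fallback uses known chemistry, sets out from 13 and comes back at 15. Compound 13 is heated with (S)-1-phenylethanol and catalytic camphorsulfonic acid in toluene over molecular sieves (classical pseudo-ester formation). This gives two diastereomers, the (3S)-3-[(1S)-1-phenylethoxy] acetal depsidone F1 and the (3R)-3-[(1S)-1-phenylethoxy] acetal depsidone F2. They are separated by chromatography or crystallisation, and F2 is re-equilibrated with the same acid and recycled. Hydrogenolysis of F1 under the conditions of step 7 cleaves the benzylic O–C bond and gives 15 directly.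

Step 4 (SNAr of a hindered fluoride with a trianion). Risks are arylation at the 7- or 5-oxygen, air oxidation of the polyphenoxide, and loss of the pseudo-ester. The fallback replaces polyanion selectivity by protecting-group control, sets out from 5 and comes back at 11. Compound 5 is alkylated at its most acidic, unchelated phenol with one equivalent of BnBr and KHCO3 in DMF to give rac-5-(benzyloxy)-4,7-dihydroxy-3-methoxy-2-benzofuran-1(3H)-one F3. Coupling of F3 with 10 (t-BuOK, DMSO), where only the chelated 7-OH can compete, gives the 5-O-benzyl diaryl ether acid F4. Hydrogenolysis of F4 (H2, 10% Pd/C, EtOAc) returns 11.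

Step 3 (one-pot double lithiation). Risks are incomplete or wrongly placed second lithiation, benzylic deprotonation, or aryne formation from the ortho-lithio fluoroarene. The fallback installs the carboxyl by halogenation and carbonylation, sets out from 6 and comes back at 10. Only the first lithiation and DMF quench are run and worked up to give 2-fluoro-6-methoxy-4-methylbenzaldehyde F5. Electrophilic bromination (NBS, MeCN) para to the methoxy group gives 3-bromo-2-fluoro-6-methoxy-4-methylbenzaldehyde F6. Hydroxycarbonylation of F6 (Pd(OAc)2, 4,5-bis(diphenylphosphino)-9,9-dimethylxanthene, CO, KOAc, H2O, DMSO, 80 °C) gives 10.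

**Further compounds**
F1 | step 6 | (3S)-3-[(1S)-1-phenylethoxy] acetal depsidone | COc1cc(C)c2c(c1C=O)Oc1c(cc(O)c3c1[C@@H](O[C@@H](C)c1ccccc1)OC3=O)OC2=O
F2 | step 6 | (3R)-3-[(1S)-1-phenylethoxy] acetal depsidone | COc1cc(C)c2c(c1C=O)Oc1c(cc(O)c3c1[C@H](O[C@@H](C)c1ccccc1)OC3=O)OC2=O
F3 | step 4 | rac-5-(benzyloxy)-4,7-dihydroxy-3-methoxy-2-benzofuran-1(3H)-one | Oc1cc(OCc3ccccc3)c(O)c2c1C(=O)OC2OC
F4 | step 4 | rac-2-{[5-(benzyloxy)-7-hydroxy-3-methoxy-1-oxo-1,3-dihydro-2-benzofuran-4-yl]oxy}-3-formyl-4-methoxy-6-methylbenzoic acid | COc1cc(C)c(C(=O)O)c(Oc2c(OCc4ccccc4)cc(O)c3c2C(OC)OC3=O)c1C=O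
F5 | step 3 | 2-fluoro-6-methoxy-4-methylbenzaldehyde | COc1cc(C)cc(F)c1C=O
F6 | step 3 | 3-bromo-2-fluoro-6-methoxy-4-methylbenzaldehyde | COc1cc(C)c(Br)c(F)c1C=O
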